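At late times the share of target in target plus cross product stops moving once the starting material is consumed, so I asked what that share was while it was being consumed.

the same everywhere: gas 3.3 mM (held); time 5.0 min
- green: starting material 14 mM; second substrate 14.0 mM; everything together at the start
- blue: starting material 14 mM (fed, over 1.0 min); second substrate 14.0 mM; all else is in the flask from the start; the feed brings no volume worth counting
- red: starting material 14 mM (in portions, 2, over 1.0 min); second substrate 14.0 mM; first portion at the start, last at 1.0 min
- teal: starting material 14 mM; second substrate 14.0 mM (fed, over 1.0 min); all else is in the flask from the start; the feed brings no volume worth counting

1. the best flask by share of target in target plus cross product; "all alike" if 1.5 percentage points covers them all (green / blue / red / teal / all alike)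
2. share of target in target plus cross product at the end, green
3. share of target in target plus cross product at the end, blue
4. share of target in target plus cross product at the end, red
5. share of target in target plus cross product at the end, teal

- where a step has two of a species, its rate is k times that concentration squared, and two are used at each turn
- at the start none of partner is dissolved
- run time (green): 5.0 min

    starting material + partner → target (k1 = 7.6 /M/s)
    second substrate + partner → second product (k2 = 1.4 /M/s)
    starting material + second substrate → cross product (k3 = 1.3 /M/s)
    gas ⇌ partner, rate k4*(csat - [partner]) (k4 = 1.5 /s, csat = 3.3 mM)
    2 second substrate → self-condensation product (k5 = 3.1 /M/s)
    partner → decomposed reagent (k6 = 0.010 /s)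

1. I took the partner to stay near its saturation concentration 3.3 mM: its transfer coefficient 1.5 /s exceeds its first-order losses at the charges, 0.136 /s. In step 1 the starting material therefore saw a pseudo-first-order reaction with lifetime 39.9 s by that step by itself, and the run lasts 7.52 such lifetimes.

2. Dividing the two rates of the starting material cancels [starting material]. I named the parity concentration c*, the [second substrate] at which target and cross product form equally fast with the partner at saturation, 19.3 mM. The momentary share is c*/(c* + [second substrate]).

3. First way, for green, from the side of the starting material. Self-condensation by itself gives the second substrate a first half-life of 11.5 s, and on that step [second substrate] falls as its charge over (1 + t/half-life). Its mean over one lifetime is 6.05 mM, and c* turns that into 76.1%.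

4. Second way, for green, from the side of the second substrate, without k1. At the charges, with the partner at saturation, cross product takes 16.6% of the turnover of the second substrate. I froze that fraction for the whole of the second substrate; the charges are equal, so it counts as the same fraction of the starting material, and the share comes to 83.4%.

5. The two ways parted by 7.3 percentage points, and each cheated in its own direction. The first ignored steps that add 0.0228 /s to the 0.0868 /s of self-condensation at the start, so it kept [second substrate] too high and its share reads low. The second froze the split, but the second substrate starts out falling faster than the starting material, at 0.110 /s against 0.0433 /s. Cross product thus takes a growing part at first, and the share of the second way reads high. I committed to the middle for green, 79.8%, and reckoned no other flask.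

The forecast put blue first, with green 78% (75% to 81%), blue 88% (85% to 91%), red 86% (83% to 89%) and teal 85% (81% to 88%), holding that “holding back the starting material helps most”. Its green lies 1.8 points below mine.

The flask blue came out best at 90.4%, ahead of red at 87.2% and green at 80.2%, the order the forecast gave. Green's mean [second substrate] over the first 1.0 min was 3.99 mM, which c* turns into 82.9%. Teal's mean over the same time was 3.74 mM, which c* turns into 83.8%, and teal ended at 85.9%.

The numbers were drawn at random within sensible limits; no experiment stands behind them.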